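**Retrosynthetic overview**

1. Target ⇒ diol 25 + (E)-4-methoxycinnamic acid (ester at O19). The diene comes from Stille vinylation of a C13 enol triflate, 8α-OH/9α-H from acid-mediated oxa-cyclisation of Δ8 ene-ketone 20, and the C9–C11 bond from Negishi coupling on the enol triflate of decalone 15.
2. Ring A ⇒ semipinacol 1,2-shift in epoxy silyl ether 10. The alkenyl ring-fusion carbon C5 moves from C3 to the oxirane carbon C4, so the five-membered ring C10–C1–C2–C3–C5 becomes the six-membered ring A; the C3 carbonyl left behind is erased later.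
3. Enabling feature: in ring A, C4 is a quaternary carbon bearing CH3 (C18) and an oxygenated CH2 (C19), flanked by ring-fusion C5 and an unfunctionalised CH2 (C3). A 2-methyloxirane on a C3 carbinol delivers exactly this array on 1,2-shift.
4. 10 ⇒ enone 6 (acyl-anion addition, then sulfonium ylide) ⇒ NHC benzoin desymmetrisation of trione aldehyde 3 ⇒ 2-methylcyclohexane-1,3-dione + acrolein.
5. Ring order: ring B (commercial dione) → five-membered ring (step 2) → ring A by 5→6 expansion (step 7). The dihydropyran of step 15 is temporary.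

Key step: step 7

Remarks on the chemistry (assumptions):
- Locants follow labdane numbering throughout (ring A: C1–C5, C10; ring B: C5–C10; C17 on C8; C18/C19 on C4; C20 on C10; side chain C11–C16). β is the face of the C20 methyl, α the opposite face.
- The sense of induction of the triazolium catalyst in step 2 is not assigned in advance; the precatalyst enantiomer that gives 4 as drawn is used.
- Compound 15 is used as a mixture of C8 epimers (the 8α-methyl epimer is drawn); C8 is planarised in step 12.

**Step 1**
Reactants: 1 2-methylcyclohexane-1,3-dione; 2 acrolein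
Product: 3 3-(1-methyl-2,6-dioxocyclohexyl)propanal
Conditions: Et3N (5 mol %), EtOAc, 0 °C → rt
Reagents that add atoms: none
Why: Base-catalysed Michael addition of the cyclic 1,3-dione to acrolein should create the prochiral quaternary carbon (future C10) without forming a stereocentre.

**Step 2**
Reactants: 3 3-(1-methyl-2,6-dioxocyclohexyl)propanal
Product: 4 (3aS,7aR)-7a-hydroxy-3a-methylhexahydro-1H-indene-1,4(2H)-dione
Conditions: cis-5a,10b-dihydro-2-(pentafluorophenyl)-4H,6H-indeno[2,1-b][1,2,4]triazolo[4,3-d][1,4]oxazinium tetrafluoroborate (10 mol %, as the single enantiomer selected for 4), DBU (10 mol %), CH2Cl2, rt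
Reagents that add atoms: none
Why: NHC-catalysed intramolecular crossed benzoin reaction, in which the Breslow intermediate of the aldehyde adds to one of the two enantiotopic ketones (5-exo closure, cis ring fusion); the chiral carbene should select the ketone and thereby fix C10 (desymmetrisation) together with the carbinol carbon.

**Step 3**
Reactants: 4 cis-fused ketol
Product: 5 (S)-3a-methyl-3,3a,5,6-tetrahydro-1H-indene-1,4(2H)-dione (C3 enone conjugated to C5=C6; C9 ketone)
Conditions: SOCl2, pyridine, CH2Cl2, 0 °C
Reagents that add atoms: none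
Why: Dehydration of the tertiary α-ketol through its chlorosulfite (E2 toward C6, the only carbon with β-hydrogens) should give the conjugated enone and remove the carbinol stereocentre, leaving C10 as the only one.

**Step 4**
Reactants: 5 enedione
Product: 6 C9 ethylene ketal of 5 (dioxolane on the carbonyl next to the quaternary carbon; enone untouched)
Conditions: ethylene glycol, TsOH·H2O (cat.), 4 Å molecular sieves, rt
Reagents that add atoms: ethylene glycol, OCCO
Why: Chemoselective ketalisation of the saturated ketone over the less electrophilic conjugated ketone, as in the mono-ketalisation of the Wieland–Miescher ketone.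

**Step 5**
Reactants: 6 enone ketal
Product: 9 3α-acetyl-3β-(tert-butyldimethylsilyloxy) ketal (tertiary allylic silyl ether), via lithium alkoxide 7 (not isolated), via silylated enol ether 8 (not isolated)
Conditions: ethyl vinyl ether, t-BuLi, THF, −78 → 0 °C; 6, −78 °C; TBSOTf, −78 → 0 °C; then 0.5 M aq. oxalic acid, THF, 0 °C
Reagents that add atoms: 1-ethoxyvinyllithium, [Li]C(=C)OCC (from ethyl vinyl ether, C=COCC); tert-butyldimethylsilyl triflate, CC(C)(C)[Si](C)(C)OS(=O)(=O)C(F)(F)F; water, O
Why: 1,2-Addition of an acyl-anion equivalent to the enone carbonyl from the α face (anti to the C20 methyl), O-silylation of the hindered alkoxide and selective hydrolysis of the enol ether should give the α-silyloxy methyl ketone with 3β-O configuration.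

**Step 6**
Reactants: 9 α-silyloxy methyl ketone
Product: 10 3β-(tert-butyldimethylsilyloxy)-3α-[(R)-2-methyloxiran-2-yl] ketal (epoxy silyl ether)
Conditions: Me3S+ I−, n-BuLi, THF, −10 °C → rt
Reagents that add atoms: dimethylsulfonium methylide, C[S+](C)[CH2-] (from trimethylsulfonium iodide, C[S+](C)C.[I-])
Why: Corey–Chaykovsky epoxidation of the methyl ketone; polar Felkin–Anh control (non-chelating OTBS anti to the incoming ylide, which passes the C2 methylene rather than the C5 alkenyl group) should set the oxirane carbon C4 as drawn, and no other alkene is touched.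

**Step 7**
Reactants: 10 epoxy silyl ether
Product: 11 ring-expanded ketone: 9,9-ethylenedioxy-4α,10β-dimethyl-4β-(tert-butyldimethylsilyloxymethyl)-Δ5-octalin-3-one
Conditions: TBSOTf (0.2 equiv), 2,6-di-tert-butyl-4-methylpyridine (0.3 equiv), CH2Cl2, −78 → −40 °C
Reagents that add atoms: none
Why: TBSOTf silylates the oxirane oxygen; as the tertiary C4–O bond ionises, the C3–C5 σ bond (C5 being the alkenyl carbon of C5=C6) shifts to C4 anti to the departing oxygen, and the silyloxocarbenium ion at C3 releases TBSOTf, so the silyl group ends on O19 and the cycle is catalytic. This is a semipinacol rearrangement of a 2,3-epoxy silyl ether (Suzuki–Tsuchihashi type, with silyl triflate promotion as in the Jung non-aldol aldol reaction), used here as a cyclopentanol → cyclohexanone ring expansion. No ring is closed by cyclisation: ring A (C10–C1–C2–C3–C4–C5) arises from the five-membered ring by a suprafacial [1,2]-shift with retention at the migrating carbon. The only new stereocentre, C4, is set stereospecifically by inversion at the oxirane carbon, which turns the configuration installed in step 6 into 4α-CH3/4β-CH2OTBS. The step needs C5 rather than C2 to migrate and C4–O rather than C3–O to ionise: the sp2 carbon C5 has by far the higher migratory aptitude (π participation), and the carbinol oxygen stabilises only the cation formed by C4–O cleavage and shift. Low temperature, a hindered pyridine base and the absence of protic acid should keep the tertiary allylic silyl ether and the C9 ketal intact.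

**Step 8**
Reactants: 11 ring-expanded ketone
Product: 12 C3 enol triflate (C2=C3–OTf; Δ5 retained)
Conditions: KN(SiMe3)2, THF, −78 °C; PhNTf2, −78 → 0 °C
Reagents that add atoms: N-phenylbis(trifluoromethanesulfonimide), O=S(=O)(N(c1ccccc1)S(=O)(=O)C(F)(F)F)C(F)(F)F
Why: The ketone can enolise only toward C2 (C4 is quaternary), so enolate O-triflation should give a single enol triflate as the handle for deoxygenation.

**Step 9**
Reactants: 12 enol triflate
Product: 13 saturated trans-decalin: 9,9-ethylenedioxy-4α,10β-dimethyl-4β-(tert-butyldimethylsilyloxymethyl)-5α-H decalin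
Conditions: H2 (4 atm), PtO2, NaHCO3, EtOAc, rt
Reagents that add atoms: none
Why: Hydrogenation over Adams catalyst reduces the enol triflate to CH2–CH2 (net ketone deoxygenation) and saturates C5=C6 from the α face, because the β face is blocked by the C20 methyl and the axial C19 group, which should give the 5α-H trans ring fusion.

**Step 10**
Reactants: 13 ketal
Product: 14 decalin-9-one (4β-CH2OTBS, 5α-H)
Conditions: pyridinium p-toluenesulfonate, acetone/H2O (9:1), 56 °C
Reagents that add atoms: water, O
Why: Mild acid-catalysed acetal hydrolysis should free the C9 ketone while the hindered neopentyl TBS ether survives.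

**Step 11**
Reactants: 14 decalin-9-one
Product: 15 8-methyl-decalin-9-one (8α-methyl epimer drawn)
Conditions: LiN(i-Pr)2 (commercial solution), THF, −78 °C; MeI, −78 → 0 °C
Reagents that add atoms: iodomethane, CI
Why: Enolate alkylation at C8, the only enolisable position (C10 is quaternary); the C8 configuration is of no consequence.

**Step 12**
Reactants: 15 8-methyl ketone
Product: 16 tetrasubstituted enol triflate (C8(CH3)=C9–OTf)
Conditions: KN(SiMe3)2, THF, −78 → 0 °C; PhNTf2
Reagents that add atoms: N-phenylbis(trifluoromethanesulfonimide), O=S(=O)(N(c1ccccc1)S(=O)(=O)C(F)(F)F)C(F)(F)F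
Why: O-Triflation of the only possible enolate, with the enol triflate of 2,2,6-trimethylcyclohexanone as close precedent.

**Step 13**
Reactants: 16 enol triflate; 17 2-(2-bromoethyl)-2-methyl-1,3-dioxolane
Product: 19 Δ8 alkene bearing the ketal-protected 3-oxobutyl chain on C9, via alkylzinc bromide 18 (not isolated)
Conditions: 17, Zn dust, LiCl, THF, 40 °C; then 16, Pd(OAc)2 (5 mol %), 2-dicyclohexylphosphino-2',6'-dimethoxybiphenyl (10 mol %), THF/NMP, 60 °C
Reagents that add atoms: none
Why: Negishi sp3–sp2 cross-coupling of a functionalised primary alkylzinc halide with a hindered cyclohexenyl triflate should form the C9–C11 bond and place the tetrasubstituted C8=C9 alkene.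

**Step 14**
Reactants: 19 side-chain ketal
Product: 20 Δ8 ene-ketone (C9–CH2CH2COCH3)
Conditions: pyridinium p-toluenesulfonate, acetone/H2O (9:1), 56 °C
Reagents that add atoms: water, O
Why: Acetal hydrolysis under conditions too mild to protonate the tetrasubstituted alkene.

**Step 15**
Reactants: 20 ene-ketone
Product: 22 8α-hydroxy-13-ketone (8β-CH3 and 9α-H), via tricyclic enol ether 21 (not isolated)
Conditions: TsOH (anhydrous, 0.2 equiv), PhMe, 60 °C; then 0.5 M aq. oxalic acid, THF, rt
Reagents that add atoms: water, O
Why: Acid-mediated cation–olefin cyclisation terminated by the carbonyl oxygen: protonation at C9 from the α face (axial) and capture of the C8 cation by the ketone oxygen from the α (equatorial) side should give the trans-fused six-membered enol ether under thermodynamic control (sclareol oxide pattern), whose enol ether hydrolysis then unveils 8α-OH and the methyl ketone.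

**Step 16**
Reactants: 22 hydroxy ketone
Product: 23 13-triflyloxy-13(16)-ene (2-triflyloxy-1-alkene; 8α-OH free)
Conditions: LiN(i-Pr)2 (commercial solution, 2.3 equiv), THF, −78 °C; PhNTf2, −78 → 0 °C
Reagents that add atoms: N-phenylbis(trifluoromethanesulfonimide), O=S(=O)(N(c1ccccc1)S(=O)(=O)C(F)(F)F)C(F)(F)F
Why: Kinetic deprotonation of the methyl ketone at CH3 and O-triflation should give the terminal enol triflate, the hindered tertiary alkoxide remaining unreactive.

**Step 17**
Reactants: 23 enol triflate
Product: 24 19-O-TBS 8α-hydroxylabda-13(16),14-diene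
Conditions: tributyl(vinyl)stannane, Pd(PPh3)4 (5 mol %), LiCl, THF, 65 °C
Reagents that add atoms: tributyl(vinyl)stannane, C=C[Sn](CCCC)(CCCC)CCCC
Why: Stille coupling of a 2-triflyloxy-1-alkene with a vinylstannane is a standard entry to 2-substituted 1,3-butadienes and tolerates the free tertiary alcohol.

**Step 18**
Reactants: 24 silyl ether
Product: 25 labda-13(16),14-diene-8α,19-diol
Conditions: Bu4NF, THF, rt → 50 °C
Reagents that add atoms: none
Why: Fluoride-mediated desilylation, compatible with the 1,3-diene and the tertiary alcohol.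

**Step 19**
Reactants: 25 diol; 26 (E)-4-methoxycinnamic acid
Product: 27 CNP0249194.1 (8α-hydroxylabda-13(16),14-dien-19-yl (E)-4-methoxycinnamate)
Conditions: DCC, DMAP (cat.), CH2Cl2, 0 °C → rt
Reagents that add atoms: none
Why: Steglich esterification should acylate the primary C19 hydroxyl selectively over the hindered tertiary C8 hydroxyl, with the E geometry of the acid retained.

**Compound list**

1 | 2-methylcyclohexane-1,3-dione | CC1C(=O)CCCC1=O | starting material
2 | acrolein | C=CC=O | starting material
3 | 3-(1-methyl-2,6-dioxocyclohexyl)propanal | CC1(CCC=O)C(=O)CCCC1=O | intermediate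
4 | (3aS,7aR)-7a-hydroxy-3a-methylhexahydro-1H-indene-1,4(2H)-dione (cis ketol) | C[C@]12CCC(=O)[C@@]1(O)CCCC2=O | intermediate
5 | (S)-3a-methyl-3,3a,5,6-tetrahydro-1H-indene-1,4(2H)-dione | C[C@]12CCC(=O)C1=CCCC2=O | intermediate
6 | C9 ethylene ketal of 5 | C[C@]12CCC(=O)C1=CCCC23OCCO3 | intermediate
7 | lithium 3β-alkoxide of the 3α-(1-ethoxyvinyl) adduct | C[C@]12CC[C@@](O[Li])(C(=C)OCC)C1=CCCC23OCCO3 | intermediate
8 | 3β-OTBS 3α-(1-ethoxyvinyl) ketal | C[C@]12CC[C@@](O[Si](C)(C)C(C)(C)C)(C(=C)OCC)C1=CCCC23OCCO3 | intermediate
9 | 3α-acetyl-3β-OTBS ketal | C[C@]12CC[C@@](O[Si](C)(C)C(C)(C)C)(C(C)=O)C1=CCCC23OCCO3 | intermediate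
10 | 3β-OTBS 3α-[(R)-2-methyloxiran-2-yl] ketal | C[C@]12CC[C@@](O[Si](C)(C)C(C)(C)C)([C@@]3(C)CO3)C1=CCCC24OCCO4 | intermediate
11 | 9,9-ethylenedioxy-4α,10β-dimethyl-4β-(TBSO-methyl)-Δ5-octalin-3-one | C[C@]12CCC(=O)[C@](C)(CO[Si](C)(C)C(C)(C)C)C1=CCCC23OCCO3 | intermediate
12 | C3 enol triflate of 11 (Δ2, Δ5) | C[C@]12CC=C(OS(=O)(=O)C(F)(F)F)[C@](C)(CO[Si](C)(C)C(C)(C)C)C1=CCCC23OCCO3 | intermediate
13 | 9,9-ethylenedioxy-4α,10β-dimethyl-4β-(TBSO-methyl)-5α-H trans-decalin | C[C@]12CCC[C@](C)(CO[Si](C)(C)C(C)(C)C)[C@@H]1CCCC23OCCO3 | intermediate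
14 | 4α,10β-dimethyl-4β-(TBSO-methyl)-5α-H decalin-9-one | C[C@]12CCC[C@](C)(CO[Si](C)(C)C(C)(C)C)[C@@H]1CCCC2=O | intermediate
15 | 8-methyl derivative of 14 (8α-methyl epimer drawn) | C[C@]12CCC[C@](C)(CO[Si](C)(C)C(C)(C)C)[C@@H]1CC[C@@H](C)C2=O | intermediate
16 | C9 enol triflate with C8(CH3)=C9 | C[C@]12CCC[C@](C)(CO[Si](C)(C)C(C)(C)C)[C@@H]1CCC(C)=C2OS(=O)(=O)C(F)(F)F | intermediate
17 | 2-(2-bromoethyl)-2-methyl-1,3-dioxolane | BrCCC1(C)OCCO1 | starting material
18 | [2-(2-methyl-1,3-dioxolan-2-yl)ethyl]zinc bromide | Br[Zn]CCC1(C)OCCO1 | intermediate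
19 | Δ8 alkene with C9–CH2CH2–(2-methyl-1,3-dioxolan-2-yl) chain and 19-OTBS | C[C@]12CCC[C@](C)(CO[Si](C)(C)C(C)(C)C)[C@@H]1CCC(C)=C2CCC3(C)OCCO3 | intermediate
20 | Δ8 ene-ketone (C9–CH2CH2COCH3; 19-OTBS) | C[C@]12CCC[C@](C)(CO[Si](C)(C)C(C)(C)C)[C@@H]1CCC(C)=C2CCC(C)=O | intermediate
21 | 8α,13-epoxy-12-ene tricyclic enol ether (19-OTBS) | C[C@]12CCC[C@](C)(CO[Si](C)(C)C(C)(C)C)[C@@H]1CC[C@@]3(C)OC(C)=CC[C@H]23 | intermediate
22 | 19-OTBS 8α-hydroxy-14,15-dinorlabdan-13-one | C[C@]12CCC[C@](C)(CO[Si](C)(C)C(C)(C)C)[C@@H]1CC[C@@](C)(O)[C@@H]2CCC(C)=O | intermediate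
23 | 19-OTBS 8α-hydroxy-13-triflyloxy-14,15-dinorlabd-13(16)-ene | C[C@]12CCC[C@](C)(CO[Si](C)(C)C(C)(C)C)[C@@H]1CC[C@@](C)(O)[C@@H]2CCC(=C)OS(=O)(=O)C(F)(F)F | intermediate
24 | 19-OTBS labda-13(16),14-dien-8α-ol | C[C@]12CCC[C@](C)(CO[Si](C)(C)C(C)(C)C)[C@@H]1CC[C@@](C)(O)[C@@H]2CCC(=C)C=C | intermediate
25 | labda-13(16),14-diene-8α,19-diol | C[C@]12CCC[C@](C)(CO)[C@@H]1CC[C@@](C)(O)[C@@H]2CCC(=C)C=C | intermediate
26 | (E)-4-methoxycinnamic acid | COc1ccc(/C=C/C(=O)O)cc1 | starting material
27 | CNP0249194.1, 8α-hydroxylabda-13(16),14-dien-19-yl (E)-4-methoxycinnamate | C=CC(=C)CC[C@@H]1[C@@]2(C)CCC[C@](C)(COC(=O)/C=C/c3ccc(OC)cc3)[C@@H]2CC[C@@]1(C)O | target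

Total step count: 19. Longest linear sequence: 19 steps (from compound 1).

**Steps most likely to fail, with fallbacks**

Step 6. The risk is insufficient or reversed facial selectivity of the ylide addition (for example by lithium chelation to the silyloxy group), which would set the oxirane carbon, and hence C4, wrongly. The fallback sets out from compound 6 and replaces steps 5 and 6. Isopropenylmagnesium bromide with CeCl3 (THF, −78 °C) should add to the α face of the ketone and give the tertiary allylic alcohol F1. Hydroxyl-directed epoxidation with VO(acac)2 and t-BuOOH (CH2Cl2, 0 °C) should then give the epoxy alcohol F2. Allylic 1,2-strain places the small C2 methylene next to the alkene methyl, which leads to the same oxirane configuration, and the ring alkene is screened on its β face by the C20 methyl. Silylation of F2 with TBSOTf and 2,6-lutidine returns to the route at compound 10.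

Step 9. The risk is slow or wrong-face delivery of hydrogen to the C5=C6 alkene, which lies between two quaternary carbons; the consequence would be incomplete reduction or a cis ring fusion. The fallback sets out from compound 11 and replaces steps 8 and 9. Hydrogen-atom-transfer hydrogenation with Mn(dpm)3 (dpm = dipivaloylmethanato), PhSiH3 and t-BuOOH in i-PrOH reduces the alkene through the C5 radical and should give the thermodynamically preferred trans-fused saturated ketone F3. Enolate triflation (KN(SiMe3)2, PhNTf2) then gives the enol triflate F4. Its hydrogenation over PtO2, now without any stereochemical demand, returns to the route at compound 13.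

Step 15. The risk is diversion of the cationic cascade: closure of a spiro ether at C9, a methyl shift from C10, wandering of the double bond, or C–O bond formation on the β face. The fallback sets out from compound 19 and replaces steps 14 and 15. Hydroboration of the tetrasubstituted alkene with BH3·THF (0 → 50 °C) followed by NaOH/H2O2 adds H and OH syn from the less hindered α face, with boron on the less hindered C8, and should give the hydroxy ketal F5 (8α-OH, 9α-H). Hydrolysis of the side-chain ketal with pyridinium p-toluenesulfonate in aqueous acetone returns to the route at compound 22.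

**Further compounds**

F1 | step 6 | 3β-hydroxy-3α-isopropenyl ketal (tertiary allylic alcohol) | C[C@]12CC[C@@](O)(C(C)=C)C1=CCCC23OCCO3
F2 | step 6 | 3β-hydroxy-3α-[(R)-2-methyloxiran-2-yl] ketal (epoxy alcohol) | C[C@]12CC[C@@](O)([C@@]3(C)CO3)C1=CCCC24OCCO4
F3 | step 9 | 9,9-ethylenedioxy-4α,10β-dimethyl-4β-(TBSO-methyl)-5α-H decalin-3-one | C[C@]12CCC(=O)[C@](C)(CO[Si](C)(C)C(C)(C)C)[C@@H]1CCCC23OCCO3
F4 | step 9 | C3 enol triflate of F3 | C[C@]12CC=C(OS(=O)(=O)C(F)(F)F)[C@](C)(CO[Si](C)(C)C(C)(C)C)[C@@H]1CCCC23OCCO3
F5 | step 15 | 19-OTBS 8α-hydroxy-9α-H side-chain ketal | C[C@]12CCC[C@](C)(CO[Si](C)(C)C(C)(C)C)[C@@H]1CC[C@@](C)(O)[C@@H]2CCC3(C)OCCO3
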